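## Structural features

- The target is a guaiane ester. Cyclopentane ring A (C1–C5) is fused through the C1–C5 bond to cycloheptene ring B (C1, C5, C6, C7, C8, C9, C10). Guaiane numbering is used throughout: C4 bears C15H3 and OH, C10 bears C14H3, and C7 bears the isopropyl group C11–C13.
- The only alkene is the tetrasubstituted C1=C10 bond, so C1 is sp2 and C5 is the only stereogenic fusion atom.
- The five contiguous stereocentres C4–C5–C6–C7–C8 are (4S,5S,6R,7S,8S). With the face of H5 called α, the atoms H6, H7, C15 and O8 are α, while O4, O6 and the isopropyl group are β.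
- O4, O6 and O8 form a 1,3,5-triol array (4,6-syn, 6,8-anti). Only O8 is acylated, by vanillic acid, whose phenol stays free.
- The fragile points are the tertiary C4 carbinol (elimination), the C1=C10 bond (it can drift while C8 is a carbonyl), every β-hydroxy ketone stage (retro-aldol, E1cB), and the phenolic aryl ester.
- The real difficulty is ring B. It is a seven-membered ring with a tetrasubstituted alkene at the fusion, and O6 sits on its concave β face, cis to both carbon neighbours (C4 on C5 and the isopropyl group on C7).
- The feature exploited is the substitution order around ring B: C1 (carbon chain), C10 (CH3), C9 (H), C8 (O), C7 (isopropyl), C6 (H). This reproduces, atom for atom, the benzene ring of thymol substituted para to its OH.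
- C5 is the one extra ring atom and also the atom that ties C2–C3–C4 of ring A back on, so the key step inserts C5 as a keto-carbene between C1 and C6 of that arene.

## Logic of the disconnections

**18 ⇒ 14 + 15 (through 17 and 16).** The bonds cut are O8–C(=O)Ar and, as a mask, the phenolic O–CH2Ph bond of 17. This is the only bond between the two halves, and cutting it leaves a C15 triol and a purchasable acid. The forward step must acylate O8 in the presence of O6 and O4. The phenol mask must leave without touching C1=C10.

**14 ⇒ 13.** The C8–H bond is cut, taking the carbinol back to a ketone. One stereocentre disappears, C7 becomes epimerisable toward its equatorial arrangement, and O6 stands 1,3 to the carbonyl. The forward step must bring hydride to the β face of C8, on the side of O6.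

**13 ⇒ 10.** The C6–O and C7–H bonds are cut. A β-hydroxy ketone is the retron of an oxa-Michael addition, and O4 is 1,3-syn to O6, so it can carry the incoming oxygen. Two stereocentres are removed. The forward step must deliver oxygen to the hindered concave face and must stay mild, because 10 holds two skipped alkenes.

**10 ⇒ 9.** The C9–H bond is cut, taking the C8 ketone back to its silyl trienol ether. This restores the fully unsaturated ring B that a ring-expanded arene delivers directly. The forward protonation must occur at C9 and not at C1.

**9 ⇒ 8.** The C4–C15 bond is cut. C4 loses its stereocentre, and a ketone appears next to C5, which is the retron of a keto-carbene. The forward step must add methyl to a very enolisable ketone, from the α face.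

**8 ⇒ 6 (key disconnection).** The C5–C1 and C5–C6 bonds are cut and ring B collapses to a benzene ring.

- Both rings, the tetrasubstituted C1=C10 alkene, the oxygen at C8, the isopropyl group at C7 and the C6=C7 handle all come from one operation.
- The precursor is a flat arene with a four-carbon chain, no ring other than benzene and no stereocentre.
- The forward step must choose the C1–C6 bond over the C1–C10 bond, choose one enantiotopic arene face, and avoid rearomatisation.
- In one sentence, the route is an enantioselective intramolecular Buchner ring expansion of 6. That sentence does not describe the aldol/metathesis plan drawn first.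

**6 ⇒ 4 ⇒ 3.** The C5=N2 bond and the O–Si bond are cut. This leaves a simple methyl ketone whose CH3 is the future C5. The forward step needs diazo transfer at the methyl side only.

**3 ⇒ 1 + 2.** The C1–C2 bond is cut. It joins a ten-carbon arene to a four-carbon enone, both commercial. The forward step needs attack para to the OH of 1.

## Other disconnections considered

**Alternative 1:** (the first that comes to mind)

- *Cut:* C1=C10 by ring-closing metathesis, after C5–C6 by an aldol addition.
- *Forward key step:* the seco-diene A1, built from a cyclopentanone enolate and a chiral β-alkoxy aldehyde, is closed with second-generation Grubbs catalyst.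
- *Grounds for preferring the chosen plan:*
  - Two 1,1-disubstituted alkenes would have to give a tetrasubstituted alkene inside a seven-membered ring next to C5, which is the slowest class of metathesis.
  - The closure sets no stereocentre.
  - The acyclic C6–C7–C8 triad, C4 and C5 each need their own stereocontrolled step and protecting groups, so the sequence is clearly longer.

**Alternative 2:**

- *Cut:* C1–C5, transannular.
- *Forward key step:* Lewis acid opening of the epoxygermacrene A2. The C1=C10 π bond attacks C5 anti to the C5–O bond, O stays on C4, and the C10 cation loses H1.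
- *Grounds for preferring the chosen plan:*
  - Net anti addition across an (E)-configured C4=C5 bond places O4 cis to H5, which is opposite to the target.
  - A2 would therefore have to be the cis-epoxide of a (4Z)-alkene.
  - A ten-membered ring with one E alkene, one cis-epoxide and three stereocentres is no simpler than the target.
  - Proton loss from C10 can take three directions, and the free O6 next to the epoxide invites other openings.

**Alternative 3:**

- *Cut:* C5–C6 by a [3,3] shift.
- *Forward key step:* the cis-divinylcyclopropane A3 rearranges through the boat transition state (Cope rearrangement) to the cycloheptadiene A4, with C1=C10 in place and H5/H6 cis. Hydroboration of C7=C8 from the α face would then set H7 and O8 syn, as required.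
- *Grounds for preferring the chosen plan:*
  - A3 needs three independent stereochemical elements: C4, the absolute configuration of a cyclopropane with a quaternary C10, and an enol ether geometry that must distinguish isopropyl from cyclopropyl.
  - None of these elements controls another.
  - The precursor is therefore about as complex as the product, and it takes more steps to reach than 6.

Key step: step 4

Assumption: the sense of induction of Rh2(S-PTTL)4 on 6 cannot be derived from first principles. If the (S) series leads to the antipode of 8, the antipodal catalyst Rh2(R-PTTL)4 is used.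

## Steps

**Step 1**
Reactants: 1 thymol (2-isopropyl-5-methylphenol); 2 methyl vinyl ketone (but-3-en-2-one)
Product: 3 4-(4-hydroxy-5-isopropyl-2-methylphenyl)butan-2-one
Conditions: 1 (3 equiv), 2 (1 equiv), Amberlyst 15 (sulfonic acid resin), toluene, 60 °C
Reagents that add atoms: none
Why: Acid-catalysed Friedel–Crafts conjugate alkylation of a phenol with an enone, the reaction type by which simple phenols are turned into 4-arylbutan-2-ones. The position para to OH (future C1) is the most activated and least hindered open site, the free ortho site being wedged between OH and CH3, and the excess of 1 limits double alkylation.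

**Step 2**
Reactants: 3 4-(4-hydroxy-5-isopropyl-2-methylphenyl)butan-2-one
Product: 4 4-[4-(tert-butyldimethylsilyloxy)-5-isopropyl-2-methylphenyl]butan-2-one
Conditions: TBSCl, imidazole, DMF, rt
Reagents that add atoms: tert-butyldimethylsilyl chloride, CC(C)(C)[Si](C)(C)Cl
Why: Standard silylation of a phenol. The bulky silyl ether keeps the ring electron-rich for step 4, resists loss after ipso attack, and later makes O8 an enol silane that buffered fluoride can release.

**Step 3**
Reactants: 4 4-[4-(tert-butyldimethylsilyloxy)-5-isopropyl-2-methylphenyl]butan-2-one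
Product: 6 1-diazo-4-[4-(tert-butyldimethylsilyloxy)-5-isopropyl-2-methylphenyl]butan-2-one, via trifluoroacetyl diketone 5 (not isolated)
Conditions: LiHMDS, THF, −78 °C; CF3CO2CH2CF3; aq HCl; then 4-AcNHC6H4SO2N3, Et3N, H2O (1 equiv), MeCN, rt
Reagents that add atoms: 2,2,2-trifluoroethyl trifluoroacetate, O=C(OCC(F)(F)F)C(F)(F)F (CF3CO group of 5 only); 4-acetamidobenzenesulfonyl azide, CC(=O)Nc1ccc(cc1)S(=O)(=O)N=[N+]=[N-] (N2 of 6)
Why: Detrifluoroacetylative diazo transfer: kinetic deprotonation at the CH3 side (future C5), Claisen trifluoroacetylation to 5, then diazo transfer with loss of the CF3CO group gives the terminal diazoketone without diazomethane. The aryl silyl ether is inert to LiHMDS at −78 °C.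

**Step 4**
Reactants: 6 1-diazo-4-[4-(tert-butyldimethylsilyloxy)-5-isopropyl-2-methylphenyl]butan-2-one
Product: 8 (8aR)-6-(tert-butyldimethylsilyloxy)-4-methyl-7-isopropyl-3,8a-dihydroazulen-1(2H)-one, via norcaradiene 7 (not isolated)
Conditions: Rh2(S-PTTL)4 (1 mol %; PTTL = N-phthaloyl-tert-leucinate), CH2Cl2, 0 °C, slow addition of 6; short plug of neutral alumina, used at once
Reagents that add atoms: none
Why: Loss of N2 from 6 at the divalent rhodium centre gives an electrophilic keto-carbenoid at C5 that adds across the C1–C6 π bond of the arene, which is the intramolecular Buchner reaction of an aryl diazoketone, a known reaction type with enantioselective versions under chiral dirhodium carboxylates and copper bis(oxazoline) complexes. Ring A closes by C5–C1 bond formation (5-exo attack on the ipso carbon through the tether C2–C3–C4) and a cyclopropane closes by C5–C6 bond formation, which gives norcaradiene 7. Disrotatory 6π electrocyclic opening of the C1–C6 bond of 7 then turns the six-membered ring into seven-membered ring B and leaves C1=C10 tetrasubstituted, C8=C9 as a silyl enol ether and C6=C7 next to the isopropyl group. C5 is the only stereocentre that survives, and it is fixed by which enantiotopic face of the arene meets the carbenoid, a choice made by the chiral carboxylate pocket of the catalyst. Regioselectivity for C1–C6 over C1–C10 is secured by the ortho methyl group on C10, which blocks the second ipso–ortho bond, whereas C6 bears only H. Insertion does not compete because the atom placed for five-membered-ring C–H insertion is C1, which has no hydrogen. The bulky silyl group disfavours desilylation after ipso attack, and acid-free, cold, short handling holds back rearomatisation of 7 and enolisation at C5.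

**Step 5**
Reactants: 8 (8aR)-6-(tert-butyldimethylsilyloxy)-4-methyl-7-isopropyl-3,8a-dihydroazulen-1(2H)-one
Product: 9 (1S,8aR)-6-(tert-butyldimethylsilyloxy)-1,4-dimethyl-7-isopropyl-1,2,3,8a-tetrahydroazulen-1-ol
Conditions: MeLi, CeCl3, THF, −78 °C; then 8, −78 °C; aq NH4Cl
Reagents that add atoms: methyllithium, [Li]C
Why: Organocerium 1,2-addition, the standard answer to readily enolisable ketones (C5–H is α to the ketone and doubly allylic), since the weakly basic, oxophilic reagent should add faster than it deprotonates. On ring A, C5 carries C6 on the β face and only H on the α face, so methyl should enter α (trans to C6) and O4 becomes β, which sets C4 as S.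

**Step 6**
Reactants: 9 (1S,8aR)-6-(tert-butyldimethylsilyloxy)-1,4-dimethyl-7-isopropyl-1,2,3,8a-tetrahydroazulen-1-ol
Product: 10 (1S,8aR)-1-hydroxy-1,4-dimethyl-7-isopropyl-2,3,5,8a-tetrahydroazulen-6(1H)-one (4β-hydroxyguaia-1(10),6-dien-8-one)
Conditions: TBAF, AcOH, THF, −78 to −20 °C
Reagents that add atoms: none
Why: Fluoride cleaves the enol silane, and AcOH protonates the extended enolate kinetically at its α carbon C9 (deconjugative protonation), which keeps C1=C10 in place and leaves C6=C7 conjugated with the new C8 ketone. The buffer and low temperature hold back drift of the skipped alkenes, and C4 and C5 are not touched.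

**Step 7**
Reactants: 10 4β-hydroxyguaia-1(10),6-dien-8-one
Product: 13 4β,6β-dihydroxyguai-1(10)-en-8-one (5αH,7αH), via boronic hemiester 11 (not isolated), via cyclic boronate 12 (not isolated)
Conditions: PhB(OH)2, 4 Å MS, DABCO (20 mol %), N,N'-bis[3,5-bis(trifluoromethyl)phenyl]thiourea (20 mol %), toluene, rt; then 30% H2O2, pH 7 buffer, THF, 0 °C
Reagents that add atoms: phenylboronic acid, OB(O)c1ccccc1
Why: Boronic-acid-tethered intramolecular oxa-Michael addition of a δ-hydroxy enone: O4 binds the boronic acid as 11, and the amine-activated B–OH oxygen adds 6-exo-trig to C6, which it can reach only on the concave β face where O4 stands, so the 4,6-syn relation is set in 12. The enolate should be protonated at C7 from the open α face, which is also the thermodynamic result (equatorial isopropyl). Buffered peroxide then oxidises the B–C bond and frees 13.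

**Step 8**
Reactants: 13 4β,6β-dihydroxyguai-1(10)-en-8-one
Product: 14 guai-1(10)-ene-4β,6β,8α-triol
Conditions: Me4NBH(OAc)3, MeCN/AcOH, −30 °C
Reagents that add atoms: none
Why: Evans–Saksena hydroxyl-directed reduction: ligand exchange at O6, which is axial on the β face and 1,3 to the carbonyl, delivers hydride inside the complex to the β face of C8 and should give the 8α (equatorial) carbinol, 1,3-anti to O6. The reagent does not reduce unbound ketones or alkenes, and the cold acidic medium should not move C1=C10.

**Step 9**
Reactants: 14 guai-1(10)-ene-4β,6β,8α-triol; 15 4-(benzyloxy)-3-methoxybenzoic acid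
Product: 17 4β,6β-dihydroxyguai-1(10)-en-8α-yl 4-(benzyloxy)-3-methoxybenzoate, via mixed anhydride 16 (not isolated)
Conditions: 15 (1.05 equiv), 2,4,6-Cl3C6H2COCl, Et3N, toluene, rt; then 14, DMAP, 0 °C to rt
Reagents that add atoms: 2,4,6-trichlorobenzoyl chloride, O=C(Cl)c1c(Cl)cc(Cl)cc1Cl (atoms kept in 16 only)
Why: Yamaguchi esterification. O8 is an equatorial, menthol-like secondary hydroxyl next to a CH2 group, O6 is axial on the concave face between two branched carbons and hydrogen-bonded to O4, and O4 is tertiary, so about one equivalent of 16 should acylate O8 only.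

**Step 10**
Reactants: 17 4β,6β-dihydroxyguai-1(10)-en-8α-yl 4-(benzyloxy)-3-methoxybenzoate
Product: 18 target, (4S,5S,6R,7S,8S)-4,6-dihydroxyguai-1(10)-en-8-yl 4-hydroxy-3-methoxybenzoate
Conditions: H2 (1 atm), Pd/C, EtOAc, rt
Reagents that add atoms: none
Why: Hydrogenolysis of a benzyl aryl ether. The tetrasubstituted C1=C10 alkene, the alkyl aryl ester and the alcohols should be inert at one atmosphere and room temperature, and no stereocentre is touched.

## Compound list

1 | thymol | Cc1ccc(C(C)C)c(O)c1 | starting material
2 | methyl vinyl ketone | C=CC(C)=O | starting material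
3 | 4-(4-hydroxy-5-isopropyl-2-methylphenyl)butan-2-one | CC(=O)CCc1cc(C(C)C)c(O)cc1C | intermediate
4 | 4-[4-(tert-butyldimethylsilyloxy)-5-isopropyl-2-methylphenyl]butan-2-one | CC(=O)CCc1cc(C(C)C)c(O[Si](C)(C)C(C)(C)C)cc1C | intermediate
5 | 1,1,1-trifluoro-6-[4-(tert-butyldimethylsilyloxy)-5-isopropyl-2-methylphenyl]hexane-2,4-dione (not isolated) | O=C(CC(=O)C(F)(F)F)CCc1cc(C(C)C)c(O[Si](C)(C)C(C)(C)C)cc1C | intermediate
6 | 1-diazo-4-[4-(tert-butyldimethylsilyloxy)-5-isopropyl-2-methylphenyl]butan-2-one | [N-]=[N+]=CC(=O)CCc1cc(C(C)C)c(O[Si](C)(C)C(C)(C)C)cc1C | intermediate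
7 | norcaradiene valence tautomer of 8 (cyclopropane C1–C5–C6, diene C7=C8–C9=C10; not isolated) | O=C1CC[C@]23[C@H]1[C@H]2C(C(C)C)=C(O[Si](C)(C)C(C)(C)C)C=C3C | intermediate
8 | (8aR)-6-(tert-butyldimethylsilyloxy)-4-methyl-7-isopropyl-3,8a-dihydroazulen-1(2H)-one | CC(C)(C)[Si](C)(C)OC1=CC(C)=C2CCC(=O)[C@@H]2C=C1C(C)C | intermediate
9 | (1S,8aR)-6-(tert-butyldimethylsilyloxy)-1,4-dimethyl-7-isopropyl-1,2,3,8a-tetrahydroazulen-1-ol | CC(C)(C)[Si](C)(C)OC1=CC(C)=C2CC[C@](C)(O)[C@@H]2C=C1C(C)C | intermediate
10 | 4β-hydroxyguaia-1(10),6-dien-8-one (5αH) | O=C1CC(C)=C2CC[C@](C)(O)[C@@H]2C=C1C(C)C | intermediate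
11 | O4-[hydroxy(phenyl)boryl] derivative of 10 (not isolated) | O=C1CC(C)=C2CC[C@](C)(OB(O)c3ccccc3)[C@@H]2C=C1C(C)C | intermediate
12 | 4β,6β-O-phenylboranediyl derivative of 13 (not isolated) | O=C1CC(C)=C2CC[C@](C)(OB(c4ccccc4)O3)[C@@H]2[C@H]3[C@@H]1C(C)C | intermediate
13 | 4β,6β-dihydroxyguai-1(10)-en-8-one (5αH,7αH) | O=C1CC(C)=C2CC[C@](C)(O)[C@@H]2[C@H](O)[C@@H]1C(C)C | intermediate
14 | guai-1(10)-ene-4β,6β,8α-triol | O[C@H]1CC(C)=C2CC[C@](C)(O)[C@@H]2[C@H](O)[C@@H]1C(C)C | intermediate
15 | 4-(benzyloxy)-3-methoxybenzoic acid | COc1cc(C(=O)O)ccc1OCc1ccccc1 | starting material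
16 | 4-(benzyloxy)-3-methoxybenzoic 2,4,6-trichlorobenzoic anhydride (not isolated) | COc1cc(C(=O)OC(=O)c2c(Cl)cc(Cl)cc2Cl)ccc1OCc1ccccc1 | intermediate
17 | 4β,6β-dihydroxyguai-1(10)-en-8α-yl 4-(benzyloxy)-3-methoxybenzoate | COc1cc(C(=O)O[C@H]2CC(C)=C3CC[C@](C)(O)[C@@H]3[C@H](O)[C@@H]2C(C)C)ccc1OCc1ccccc1 | intermediate
18 | 4β,6β-dihydroxyguai-1(10)-en-8α-yl 4-hydroxy-3-methoxybenzoate | COc1cc(C(=O)O[C@H]2CC(C)=C3CC[C@](C)(O)[C@@H]3[C@H](O)[C@@H]2C(C)C)ccc1O | target

## Step count and least certain steps

Total step count: 10. The longest linear sequence is 10 steps (1 to 18). Compounds 2 and 15 are bought and enter in steps 1 and 9.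

**Step 4 (key step).**

- *What may go wrong:*
  - The carbenoid may attack the ipso carbon C1, para to the donor oxygen, and the silyl group may then be lost instead of C5 closing onto C6.
  - Traces of acid may rearomatise the norcaradiene.
  - C5–H is α to the ketone and doubly allylic, so enolisation may erode the enantiomeric purity.
  - Face discrimination may be insufficient, because the arene face is marked only by remote substituents.
- *Fallback (asymmetric catalysis replaced by a racemic ring expansion and a resolution at a configurationally safe stage):* it sets out from 6. Compound 6 is decomposed with achiral Rh2(OAc)4, the carboxylate with the broadest record for this ring expansion. This gives 7 and 8 together with the antipodal norcaradiene F1 (not isolated) and the antipodal azulenone F2. Methyl addition as in step 5 gives 9 together with the antipodal carbinol F3. These carbinols no longer have an acidic C5–H and are separated by preparative chromatography on a chiral stationary phase. The route is rejoined at 9.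

**Step 1.**

- *What may go wrong:* attack at the free ortho position followed by closure of the phenol onto the ketone, double alkylation, polymerisation of 2, or acid-induced migration of the isopropyl group.
- *Fallback (cross-coupling in place of electrophilic alkylation):* it sets out from 1. Para-bromination (NBS, MeCN) gives 4-bromothymol F4. Silylation (TBSCl, imidazole) gives its silyl ether F5. A Heck reaction with but-3-en-2-ol (Pd(OAc)2, Bu4NCl, NaHCO3, DMF, 70 °C), in which β-hydride elimination toward the carbinol and tautomerisation give the saturated methyl ketone, comes back to the route at 4.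

**Step 5.**

- *What may go wrong:* deprotonation at C5 instead of addition, with loss of material and of enantiomeric purity. Attack from the β face is less likely.
- *Fallback (methylene transfer and hydride opening in place of a methyl carbanion):* it sets out from 8. Chloromethyllithium, generated in the presence of 8 (ClCH2I, MeLi·LiBr, THF, −78 °C), adds from the α face, and the alkoxide closes to the spiro-epoxide F6. LiEt3BH opens F6 at its CH2 terminus and returns to the route at 9.

**Step 7.**

- *What may go wrong:*
  - The amine may cause the two skipped alkenes of 10 to drift into conjugation before the addition occurs.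
  - The addition may be slow, because the enone is α-branched and the tether starts from a tertiary alcohol.
  - The addition may reverse.
- *Fallback (hydroxyl-directed epoxidation and reductive opening in place of conjugate addition):* it sets out from 10.
  1. Luche reduction (NaBH4, CeCl3, MeOH, −78 °C) from the open α face gives the 8β-allylic alcohol F7.
  2. VO(acac)2/t-BuOOH epoxidises C6=C7 on the β face, directed by O8 and O4 alike and faster than the merely homoallylic C1=C10, to give the epoxy alcohol F8.
  3. Dess–Martin periodinane gives the epoxy ketone F9.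
  4. SmI2 (THF/MeOH, −78 °C) cleaves the C7–O bond, keeps O6 β, and after protonation at C7 returns to the route at 13.

**Step 9.**

- *What may go wrong:* competing acylation at O6, double acylation, or a slow reaction next to the isopropyl-bearing carbon that invites forcing conditions.
- *Fallback (selectivity enforced by a temporary ring in place of kinetic discrimination):* it sets out from 14. PhB(OH)2 (toluene, 4 Å MS) ties the syn-1,3-diol O4/O6 into the triol boronate F10. Acylation of the only free hydroxyl with 16 and DMAP gives the ester boronate F11. Buffered H2O2 releases the diol and returns to the route at 17.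

## Further compounds

F1 | step 4 | antipode of norcaradiene 7 | O=C1CC[C@@]23[C@@H]1[C@@H]2C(C(C)C)=C(O[Si](C)(C)C(C)(C)C)C=C3C
F2 | step 4 | (8aS)-6-(tert-butyldimethylsilyloxy)-4-methyl-7-isopropyl-3,8a-dihydroazulen-1(2H)-one | CC(C)(C)[Si](C)(C)OC1=CC(C)=C2CCC(=O)[C@H]2C=C1C(C)C
F3 | step 4 | (1R,8aS)-6-(tert-butyldimethylsilyloxy)-1,4-dimethyl-7-isopropyl-1,2,3,8a-tetrahydroazulen-1-ol | CC(C)(C)[Si](C)(C)OC1=CC(C)=C2CC[C@@](C)(O)[C@H]2C=C1C(C)C
F4 | step 1 | 4-bromo-2-isopropyl-5-methylphenol | Cc1cc(O)c(C(C)C)cc1Br
F5 | step 1 | (4-bromo-2-isopropyl-5-methylphenoxy)(tert-butyl)dimethylsilane | Cc1cc(O[Si](C)(C)C(C)(C)C)c(C(C)C)cc1Br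
F6 | step 5 | spiro-epoxide at C4 of 8 (O4 β, CH2 α) | CC(C)(C)[Si](C)(C)OC1=CC(C)=C2CC[C@]3(OC3)[C@@H]2C=C1C(C)C
F7 | step 7 | guaia-1(10),6-diene-4β,8β-diol | O[C@@H]1CC(C)=C2CC[C@](C)(O)[C@@H]2C=C1C(C)C
F8 | step 7 | 6β,7β-epoxyguai-1(10)-ene-4β,8β-diol | O[C@@H]1CC(C)=C2CC[C@](C)(O)[C@@H]2[C@@H]3O[C@@]31C(C)C
F9 | step 7 | 6β,7β-epoxy-4β-hydroxyguai-1(10)-en-8-one | O=C1CC(C)=C2CC[C@](C)(O)[C@@H]2[C@@H]3O[C@@]31C(C)C
F10 | step 9 | 4β,6β-O-phenylboranediyl derivative of 14 | O[C@H]1CC(C)=C2CC[C@](C)(OB(c4ccccc4)O3)[C@@H]2[C@H]3[C@@H]1C(C)C
F11 | step 9 | 4β,6β-O-phenylboranediyl derivative of 17 | COc1cc(C(=O)O[C@H]2CC(C)=C3CC[C@](C)(OB(c5ccccc5)O4)[C@@H]3[C@H]4[C@@H]2C(C)C)ccc1OCc1ccccc1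
A1 | alternative 1 | 1,10-seco-diene: 1-methyl-3-methylidenecyclopentan-1-ol bearing at C2 the 1,3-dihydroxy-2-isopropyl-5-methylhex-5-enyl chain, configured as in 14 | C=C(C)C[C@H](O)[C@@H](C(C)C)[C@@H](O)[C@@H]1C(=C)CC[C@]1(C)O
A2 | alternative 2 | cis-4,5-epoxygermacr-1(10)E-ene-6,8-diol, configured to give 14 | O[C@H]1C/C(C)=C/CC[C@]2(C)O[C@@H]2[C@H](O)[C@@H]1C(C)C
A3 | alternative 3 | cis-divinylcyclopropane (cyclopropane C8–C9–C10; C10 bears CH3 and the 3-hydroxy-3-methylcyclopentenyl group, C8 bears the 2-isopropyl-silyloxyvinyl group) | C[C@]1(C[C@@H]1/C(C(C)C)=C/O[Si](C)(C)C(C)(C)C)C2=C[C@@](C)(O)CC2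
A4 | alternative 3 | 6β-(tert-butyldimethylsilyloxy)guaia-1(10),7-dien-4β-ol | CC1=C2CC[C@](C)(O)[C@@H]2[C@H](O[Si](C)(C)C(C)(C)C)C(C(C)C)=CC1
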